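## Retrosynthetic overview

1. Both ring halogens are traced back to alcohols displaced with inversion: C5–Br from a C5 silyl ether, C3–Cl from a C3 ketone by way of the 2,3-cis alcohol. The (Z)-enyne arm is traced back to an allyl group on C2 (oxidative cleavage, Peterson olefination).
2. Key disconnection: the O1–C2 bond and the C2–CH2 bond of the only ring (O1, C2, C3, C4, C5, C6) are made in one operation from an acyclic α-diazoketone whose C6 oxygen carries an allyl group. The sequence is copper carbenoid, six-membered oxonium ylide, [2,3]-sigmatropic shift of the allyl group from O1 to C2.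
3. Enabling feature: C2 lies between ring oxygen O1 and the heteroatom-bearing C3, carries a CH2–CH=C arm, and is trans to the C6 arm across O1. This O1/C2(allyl)/C3(=O) array with a 2,6-trans relationship is what an allyl oxonium ylide rearrangement delivers.
4. The acyclic precursor comes from a glycolate enolate alkylation with a preformed (E)-3-bromopent-2-enyl iodide (sets C6), a chelation-controlled acetate aldol (sets the C5 oxygen) and acylation of diazomethane.
5. Ring order: the oxane ring is the only ring and is closed in step 12; all later steps are functional-group adjustments.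

Key step: step 12

Remark: ring atoms are numbered O1, C2 (allyl or enyne arm), C3, C4, C5, C6 (bromopentenyl arm) in all names and descriptors. Diazomethane is assumed to be generated from commercial N-methyl-N-nitroso-p-toluenesulfonamide.

## Route

Step 1
Reactants: 1 pent-2-yn-1-ol
Product: 2 (Z)-3-(triethylsilyl)pent-2-en-1-ol
Conditions: Et3SiH (1.2 equiv), [Cp*Ru(MeCN)3]PF6 (1 mol%), CH2Cl2, 0 °C to rt
Reagents that add atoms: triethylsilane, CC[SiH](CC)CC
Why: Ruthenium-catalysed trans-hydrosilylation of an internal alkyne; the propargylic hydroxyl directs silicon to the distal carbon C3 and H and Si add to opposite faces, which fixes the (Z)-vinylsilane with ethyl trans to CH2OH.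

Step 2
Reactants: 2 (Z)-3-(triethylsilyl)pent-2-en-1-ol
Product: 4 (E)-3-bromopent-2-en-1-ol, via anti dibromide 3 (not isolated)
Conditions: Br2 (1.05 equiv), CH2Cl2, −78 °C; then NaOMe, MeOH, −78 °C to rt
Reagents that add atoms: bromine, BrBr
Why: Bromodesilylation with inversion; anti addition of Br2 gives dibromide 3, and methoxide-induced anti elimination of the C2 bromide and the silyl group replaces silicon by bromine with inverted alkene geometry, so Br ends trans and ethyl cis to CH2OH.

Step 3
Reactants: 4 (E)-3-bromopent-2-en-1-ol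
Product: 5 (E)-3-bromo-1-iodopent-2-ene
Conditions: I2, PPh3, imidazole, CH2Cl2, 0 °C, dark; used without storage
Reagents that add atoms: iodine, [I][I]
Why: Appel-type iodination (SN2 at the primary allylic carbon) leaves the bromoalkene geometry untouched and gives a reactive electrophile for the enolate alkylation.

Step 4
Reactants: 6 2-(allyloxy)acetic acid; 7 (S)-4-benzyl-1,3-oxazolidin-2-one
Product: 9 (S)-3-[2-(allyloxy)acetyl]-4-benzyl-1,3-oxazolidin-2-one, via mixed pivalic anhydride 8 (not isolated)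
Conditions: PivCl, Et3N, THF, −20 °C; then 7, LiCl, −20 °C to rt
Reagents that add atoms: none
Why: Mixed-anhydride N-acylation of the oxazolidinone (LiCl and Et3N activate the N–H) installs the glycolate whose allyl ether oxygen later becomes ring oxygen O1.

Step 5
Reactants: 9 (S)-3-[2-(allyloxy)acetyl]-4-benzyl-1,3-oxazolidin-2-one; 5 (E)-3-bromo-1-iodopent-2-ene
Product: 11 (S)-3-[(2R,4E)-2-(allyloxy)-5-bromohept-4-enoyl]-4-benzyl-1,3-oxazolidin-2-one, via sodium enolate 10 (not isolated)
Conditions: NaN(SiMe3)2, THF, −78 °C; then 5 (1.5 equiv), −78 to −45 °C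
Reagents that add atoms: none
Why: Auxiliary-controlled alkylation of the sodium-chelated (Z)-glycolate enolate 10; the allylic iodide attacks the face opposite the benzyl group, which sets the future C6 as (R) and attaches the complete bromopentenyl arm.

Step 6
Reactants: 11 (S)-3-[(2R,4E)-2-(allyloxy)-5-bromohept-4-enoyl]-4-benzyl-1,3-oxazolidin-2-one
Product: 12 (2R,4E)-2-(allyloxy)-5-bromohept-4-en-1-ol
Conditions: NaBH4, THF/H2O (4:1), 0 °C to rt
Reagents that add atoms: none
Why: Reductive cleavage of the N-acyl oxazolidinone with NaBH4 gives the primary alcohol without epimerisation and returns the auxiliary.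

Step 7
Reactants: 12 (2R,4E)-2-(allyloxy)-5-bromohept-4-en-1-ol
Product: 13 (2R,4E)-2-(allyloxy)-5-bromohept-4-enal
Conditions: Dess–Martin periodinane, CH2Cl2, 0 °C to rt; crude aldehyde used at once
Reagents that add atoms: none
Why: Dess–Martin oxidation under non-epimerising conditions gives the configurationally labile α-alkoxy aldehyde.

Step 8
Reactants: 13 (2R,4E)-2-(allyloxy)-5-bromohept-4-enal; 14 tert-butyl[(1-methoxyethenyl)oxy]dimethylsilane
Product: 15 methyl (3R,4R,6E)-4-(allyloxy)-7-bromo-3-hydroxynon-6-enoate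
Conditions: MgBr2·OEt2 (3 equiv), CH2Cl2, −78 to −30 °C; aqueous HCl work-up
Reagents that add atoms: none
Why: Chelation-controlled Mukaiyama aldol addition; MgBr2 bridges the aldehyde and allyloxy oxygens (Cram chelate) and the ketene acetal attacks the face away from the CH2 arm, which sets the future C5 carbinol syn to the C6 oxygen, i.e. (3R,4R).

Step 9
Reactants: 15 methyl (3R,4R,6E)-4-(allyloxy)-7-bromo-3-hydroxynon-6-enoate
Product: 16 methyl (3R,4R,6E)-4-(allyloxy)-7-bromo-3-[(tert-butyldimethylsilyl)oxy]non-6-enoate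
Conditions: TBSOTf, 2,6-lutidine, CH2Cl2, −78 to 0 °C
Reagents that add atoms: tert-butyldimethylsilyl triflate, CC(C)(C)[Si](C)(C)OS(=O)(=O)C(F)(F)F
Why: Silylation of the secondary alcohol with the reactive silyl triflate; the bulky, weakly nucleophilic silyl ether is chosen so that this oxygen stays out of the carbenoid chemistry of step 12.

Step 10
Reactants: 16 methyl (3R,4R,6E)-4-(allyloxy)-7-bromo-3-[(tert-butyldimethylsilyl)oxy]non-6-enoate
Product: 17 (3R,4R,6E)-4-(allyloxy)-7-bromo-3-[(tert-butyldimethylsilyl)oxy]non-6-enoic acid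
Conditions: LiOH·H2O, THF/MeOH/H2O, 0 °C to rt; then 1 M HCl to pH 3–4
Reagents that add atoms: lithium hydroxide, [Li+].[OH-]
Why: Saponification of the methyl ester; the β-silyloxy group tolerates LiOH at 0 °C and no stereocentre is α to the carboxyl group.

Step 11
Reactants: 17 (3R,4R,6E)-4-(allyloxy)-7-bromo-3-[(tert-butyldimethylsilyl)oxy]non-6-enoic acid
Product: 19 (4R,5R,7E)-5-(allyloxy)-8-bromo-4-[(tert-butyldimethylsilyl)oxy]-1-diazodec-7-en-2-one, via mixed isobutyl carbonic anhydride 18 (not isolated)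
Conditions: i-BuOCOCl, Et3N, Et2O, −20 °C; then CH2N2 (excess, Et2O), 0 °C to rt
Reagents that add atoms: diazomethane, C=[N+]=[N-]
Why: Arndt–Eistert-type acylation of diazomethane by the mixed carbonic anhydride 18 gives the α-diazoketone under conditions that leave the silyl ether, the allyl ether and the bromoalkene untouched.

Step 12
Reactants: 19 (4R,5R,7E)-5-(allyloxy)-8-bromo-4-[(tert-butyldimethylsilyl)oxy]-1-diazodec-7-en-2-one
Product: 21 (2R,5R,6R)-2-allyl-6-[(E)-3-bromopent-2-enyl]-5-[(tert-butyldimethylsilyl)oxy]oxan-3-one, via oxonium ylide 20 (not isolated)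
Conditions: Cu(hfacac)2 [Cu(CF3COCHCOCF3)2] (5 mol%), CH2Cl2, reflux, slow addition of 19
Reagents that add atoms: none
Why: The copper catalyst expels N2 from the diazoketone to give an electrophilic copper carbenoid, which is captured by a lone pair of the allyl ether oxygen to give the cyclic oxonium ylide 20; a [2,3]-sigmatropic shift then moves the allyl group from O1 to the ylide carbon C2 and releases the neutral oxan-3-one. The closest known reaction type is the copper-catalysed oxonium ylide formation and [2,3] rearrangement of δ-allyloxy α-diazoketones, which gives 2,6-trans-2-allyl-tetrahydropyran-3-ones. The ring (O1, C2–C6) is closed by O1–C2 bond formation, a six-membered ylide closure by attack of the ether oxygen on the carbenoid carbon. The new stereocentre C2 is controlled by C6: in the chair-like ylide the C6 arm is equatorial, the O-allyl group lies anti to it, and the allyl group migrates suprafacially on that face, so it ends trans to the C6 arm (2R). The step needs chemoselectivity for ylide formation at the allyl ether oxygen over capture by the C5 silyl ether oxygen (five-membered ylide), C–H insertion, cyclopropanation and [1,2] shift. The bulky, weakly basic silyl ether, the electron-poor bromoalkene and the electrophilic hexafluoroacetylacetonate catalyst secure it.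

Step 13
Reactants: 21 (2R,5R,6R)-2-allyl-6-[(E)-3-bromopent-2-enyl]-5-[(tert-butyldimethylsilyl)oxy]oxan-3-one
Product: 22 (2R,3R,5R,6R)-2-allyl-6-[(E)-3-bromopent-2-enyl]-5-[(tert-butyldimethylsilyl)oxy]oxan-3-ol
Conditions: LiBH(s-Bu)3, THF, −78 °C
Reagents that add atoms: none
Why: The bulky borohydride delivers hydride to the face opposite the adjacent C2 allyl group (equatorial attack on the chair with equatorial allyl), which gives the 2,3-cis alcohol (3R) needed for chloride introduction with inversion; the low temperature avoids epimerisation at C2.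

Step 14
Reactants: 22 (2R,3R,5R,6R)-2-allyl-6-[(E)-3-bromopent-2-enyl]-5-[(tert-butyldimethylsilyl)oxy]oxan-3-ol
Product: 23 (2R,3S,5R,6R)-2-allyl-6-[(E)-3-bromopent-2-enyl]-5-[(tert-butyldimethylsilyl)oxy]-3-chlorooxane
Conditions: CCl4, (n-C8H17)3P, toluene, 70 °C
Reagents that add atoms: carbon tetrachloride, ClC(Cl)(Cl)Cl
Why: Appel chlorination; the alkoxyphosphonium ion is displaced by chloride in an SN2 reaction with inversion, which sets C3 as (S) with Cl trans to the C2 arm, while the silyl ether, both alkenes and the vinyl bromide are inert.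

Step 15
Reactants: 23 (2R,3S,5R,6R)-2-allyl-6-[(E)-3-bromopent-2-enyl]-5-[(tert-butyldimethylsilyl)oxy]-3-chlorooxane
Product: 24 (2R,3S,5R,6R)-2-allyl-6-[(E)-3-bromopent-2-enyl]-3-chlorooxan-5-ol
Conditions: HF·pyridine, pyridine, THF, 0 °C to rt
Reagents that add atoms: none
Why: Fluoride-mediated cleavage of the secondary silyl ether under buffered, weakly acidic conditions that do not eliminate the secondary chloride.

Step 16
Reactants: 24 (2R,3S,5R,6R)-2-allyl-6-[(E)-3-bromopent-2-enyl]-3-chlorooxan-5-ol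
Product: 25 (2R,3S,5S,6R)-2-allyl-5-bromo-6-[(E)-3-bromopent-2-enyl]-3-chlorooxane
Conditions: CBr4, (n-C8H17)3P, toluene, 70 °C
Reagents that add atoms: carbon tetrabromide, BrC(Br)(Br)Br
Why: Appel bromination of the C5 alcohol (cis to the C6 arm) proceeds by SN2 inversion and sets C5 as (S) with Br trans to the C6 arm.

Step 17
Reactants: 25 (2R,3S,5S,6R)-2-allyl-5-bromo-6-[(E)-3-bromopent-2-enyl]-3-chlorooxane
Product: 27 2-[(2R,3S,5S,6R)-5-bromo-6-((E)-3-bromopent-2-enyl)-3-chlorooxan-2-yl]acetaldehyde, via vicinal diol 26 (not isolated)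
Conditions: OsO4 (2 mol%), NaIO4 (4 equiv), 2,6-lutidine, dioxane/H2O (3:1), rt
Reagents that add atoms: osmium tetroxide, O=[Os](=O)(=O)=O; sodium periodate, [Na+].[O-]I(=O)(=O)=O
Why: Lemieux–Johnson oxidation; OsO4 dihydroxylates the monosubstituted alkene much faster than the electron-poor trisubstituted bromoalkene and NaIO4 cleaves diol 26 to the aldehyde.

Step 18
Reactants: 27 2-[(2R,3S,5S,6R)-5-bromo-6-((E)-3-bromopent-2-enyl)-3-chlorooxan-2-yl]acetaldehyde; 28 1,3-bis(triisopropylsilyl)propyne
Product: 31 (2R,3S,5S,6R)-5-bromo-6-[(E)-3-bromopent-2-enyl]-3-chloro-2-[(Z)-5-(triisopropylsilyl)pent-2-en-4-ynyl]oxane, via lithiated propyne 29 (not isolated), via lithium silyl alkoxide adduct 30 (not isolated)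
Conditions: 28, n-BuLi, THF, −78 °C; then 27, −78 °C to rt
Reagents that add atoms: none
Why: Peterson olefination with lithiated 1,3-bis(triisopropylsilyl)propyne; the bulky silyl groups steer the addition and syn elimination through the adduct that gives the (Z)-enyne, and at −78 °C the secondary halides and the vinyl bromide should survive.

Step 19
Reactants: 31 (2R,3S,5S,6R)-5-bromo-6-[(E)-3-bromopent-2-enyl]-3-chloro-2-[(Z)-5-(triisopropylsilyl)pent-2-en-4-ynyl]oxane
Product: 32 (2R,3S,5S,6R)-5-bromo-6-[(E)-3-bromopent-2-enyl]-3-chloro-2-[(Z)-pent-2-en-4-ynyl]oxane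
Conditions: Bu4NF, THF, −20 to 0 °C
Reagents that add atoms: none
Why: Fluoride cleaves the alkynyl C–Si bond at low temperature without touching the secondary bromide and chloride, which completes the target.

## Compound list

1 | pent-2-yn-1-ol | CCC#CCO | starting material
2 | (Z)-3-(triethylsilyl)pent-2-en-1-ol | OC/C=C(/CC)[Si](CC)(CC)CC | intermediate
3 | rel-(2S,3R)-2,3-dibromo-3-(triethylsilyl)pentan-1-ol (racemic anti adduct, one enantiomer drawn; not isolated) | OC[C@H](Br)[C@](Br)(CC)[Si](CC)(CC)CC | intermediate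
4 | (E)-3-bromopent-2-en-1-ol | OC/C=C(/Br)CC | intermediate
5 | (E)-3-bromo-1-iodopent-2-ene | IC/C=C(/Br)CC | intermediate
6 | 2-(allyloxy)acetic acid | OC(=O)COCC=C | starting material
7 | (S)-4-benzyl-1,3-oxazolidin-2-one | O=C1OC[C@H](Cc2ccccc2)N1 | starting material
8 | 2-(allyloxy)acetic pivalic anhydride (not isolated) | CC(C)(C)C(=O)OC(=O)COCC=C | intermediate
9 | (S)-3-[2-(allyloxy)acetyl]-4-benzyl-1,3-oxazolidin-2-one | O=C1OC[C@H](Cc2ccccc2)N1C(=O)COCC=C | intermediate
10 | sodium (Z)-enolate of 9 (not isolated) | O=C1OC[C@H](Cc2ccccc2)N1/C([O-])=C/OCC=C.[Na+] | intermediate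
11 | (S)-3-[(2R,4E)-2-(allyloxy)-5-bromohept-4-enoyl]-4-benzyl-1,3-oxazolidin-2-one | O=C1OC[C@H](Cc2ccccc2)N1C(=O)[C@H](OCC=C)C/C=C(/Br)CC | intermediate
12 | (2R,4E)-2-(allyloxy)-5-bromohept-4-en-1-ol | OC[C@H](OCC=C)C/C=C(/Br)CC | intermediate
13 | (2R,4E)-2-(allyloxy)-5-bromohept-4-enal | O=C[C@H](OCC=C)C/C=C(/Br)CC | intermediate
14 | tert-butyl[(1-methoxyethenyl)oxy]dimethylsilane | COC(=C)O[Si](C)(C)C(C)(C)C | starting material
15 | methyl (3R,4R,6E)-4-(allyloxy)-7-bromo-3-hydroxynon-6-enoate | COC(=O)C[C@@H](O)[C@H](OCC=C)C/C=C(/Br)CC | intermediate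
16 | methyl (3R,4R,6E)-4-(allyloxy)-7-bromo-3-[(tert-butyldimethylsilyl)oxy]non-6-enoate | COC(=O)C[C@@H](O[Si](C)(C)C(C)(C)C)[C@H](OCC=C)C/C=C(/Br)CC | intermediate
17 | (3R,4R,6E)-4-(allyloxy)-7-bromo-3-[(tert-butyldimethylsilyl)oxy]non-6-enoic acid | OC(=O)C[C@@H](O[Si](C)(C)C(C)(C)C)[C@H](OCC=C)C/C=C(/Br)CC | intermediate
18 | mixed anhydride of 17 with isobutyl carbonic acid (not isolated) | CC(C)COC(=O)OC(=O)C[C@@H](O[Si](C)(C)C(C)(C)C)[C@H](OCC=C)C/C=C(/Br)CC | intermediate
19 | (4R,5R,7E)-5-(allyloxy)-8-bromo-4-[(tert-butyldimethylsilyl)oxy]-1-diazodec-7-en-2-one | [N-]=[N+]=CC(=O)C[C@@H](O[Si](C)(C)C(C)(C)C)[C@H](OCC=C)C/C=C(/Br)CC | intermediate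
20 | six-membered O-allyl oxonium ylide, drawn metal-free (not isolated) | C=CC[O+]1[CH-]C(=O)C[C@@H](O[Si](C)(C)C(C)(C)C)[C@H]1C/C=C(/Br)CC | intermediate
21 | (2R,5R,6R)-2-allyl-6-[(E)-3-bromopent-2-enyl]-5-[(tert-butyldimethylsilyl)oxy]oxan-3-one | C=CC[C@H]1O[C@H](C/C=C(/Br)CC)[C@H](O[Si](C)(C)C(C)(C)C)CC1=O | intermediate
22 | (2R,3R,5R,6R)-2-allyl-6-[(E)-3-bromopent-2-enyl]-5-[(tert-butyldimethylsilyl)oxy]oxan-3-ol | C=CC[C@H]1O[C@H](C/C=C(/Br)CC)[C@H](O[Si](C)(C)C(C)(C)C)C[C@H]1O | intermediate
23 | (2R,3S,5R,6R)-2-allyl-6-[(E)-3-bromopent-2-enyl]-5-[(tert-butyldimethylsilyl)oxy]-3-chlorooxane | C=CC[C@H]1O[C@H](C/C=C(/Br)CC)[C@H](O[Si](C)(C)C(C)(C)C)C[C@@H]1Cl | intermediate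
24 | (2R,3S,5R,6R)-2-allyl-6-[(E)-3-bromopent-2-enyl]-3-chlorooxan-5-ol | C=CC[C@H]1O[C@H](C/C=C(/Br)CC)[C@H](O)C[C@@H]1Cl | intermediate
25 | (2R,3S,5S,6R)-2-allyl-5-bromo-6-[(E)-3-bromopent-2-enyl]-3-chlorooxane | C=CC[C@H]1O[C@H](C/C=C(/Br)CC)[C@@H](Br)C[C@@H]1Cl | intermediate
26 | vicinal diol from dihydroxylation of the allyl group of 25 (new carbinol centre unspecified; not isolated) | OCC(O)C[C@H]1O[C@H](C/C=C(/Br)CC)[C@@H](Br)C[C@@H]1Cl | intermediate
27 | 2-[(2R,3S,5S,6R)-5-bromo-6-((E)-3-bromopent-2-enyl)-3-chlorooxan-2-yl]acetaldehyde | O=CC[C@H]1O[C@H](C/C=C(/Br)CC)[C@@H](Br)C[C@@H]1Cl | intermediate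
28 | 1,3-bis(triisopropylsilyl)propyne | CC(C)[Si](C(C)C)(C(C)C)CC#C[Si](C(C)C)(C(C)C)C(C)C | starting material
29 | 1-lithio-1,3-bis(triisopropylsilyl)propyne (not isolated) | [Li]C(C#C[Si](C(C)C)(C(C)C)C(C)C)[Si](C(C)C)(C(C)C)C(C)C | intermediate
30 | lithium β-silyl alkoxide adduct of 29 and 27 (two new centres unspecified; not isolated) | [Li]OC(C[C@H]1O[C@H](C/C=C(/Br)CC)[C@@H](Br)C[C@@H]1Cl)C(C#C[Si](C(C)C)(C(C)C)C(C)C)[Si](C(C)C)(C(C)C)C(C)C | intermediate
31 | (2R,3S,5S,6R)-5-bromo-6-[(E)-3-bromopent-2-enyl]-3-chloro-2-[(Z)-5-(triisopropylsilyl)pent-2-en-4-ynyl]oxane | CC(C)[Si](C(C)C)(C(C)C)C#C/C=C\C[C@H]1O[C@H](C/C=C(/Br)CC)[C@@H](Br)C[C@@H]1Cl | intermediate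
32 | (2R,3S,5S,6R)-5-bromo-6-[(E)-3-bromopent-2-enyl]-3-chloro-2-[(Z)-pent-2-en-4-ynyl]oxane | C#C/C=C\C[C@H]1O[C@H](C/C=C(/Br)CC)[C@@H](Br)C[C@@H]1Cl | target

## Step count and risks

Total step count: 19. Longest linear sequence: 18 steps (1 → 2 → 4 → 5 → 11 → … → 32; step 4 is the only step outside it).

Steps most likely to fail:

**Step 12.** The copper carbenoid may be diverted before or after ylide formation: capture by the C5 silyl ether oxygen (five-membered ylide and silyl transfer), C–H insertion, cyclopropanation of the allyl group, [1,2] shift, or erosion of the 2,6-trans selectivity. The fallback sets out from 13 and comes back at 22; it closes the ring by olefin metathesis and makes the C2–allyl bond by epoxide opening. Chelation-controlled addition of vinylmagnesium bromide to 13 (MgBr2·OEt2, CH2Cl2, −78 °C) should give the syn allylic alcohol F1, which is silylated (TBSOTf, 2,6-lutidine) to the silyl ether F2. Ring-closing metathesis between the O-allyl group and the new vinyl group (second-generation Grubbs catalyst, toluene, 40 °C) gives the 3,6-dihydro-2H-pyran F3, which is not isolated. Adding 2-propanol and NaOH and heating to 110 °C converts the ruthenium carbene into a ruthenium hydride that moves the double bond into conjugation with O1 to give the cyclic enol ether F4. Epoxidation with dimethyldioxirane (acetone/CH2Cl2, −78 to 0 °C) anti to the pseudoaxial silyloxy group gives the epoxide F5 (not isolated). Triallylborane (THF, −78 to 0 °C) opens it with syn delivery of the allyl group to C2, cis to the C3 oxygen and trans to the C6 arm, to give 22.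

**Step 16.** The activated C5 oxygen may undergo E2 elimination (towards C4 or C6) or be displaced with participation of ring oxygen O1 (retention or ring contraction) instead of clean SN2 inversion. The fallback sets out from 24 and comes back at 25; it separates activation from displacement. 24 is converted with chloromethanesulfonyl chloride and 2,6-lutidine (CH2Cl2, 0 °C) into the chloromethanesulfonate F6, which is then displaced by soluble bromide (Bu4NBr, toluene, 50 °C) with inversion to give 25.

**Step 18.** The strongly basic lithiated silylpropyne may enolise the β-alkoxy aldehyde and trigger β-elimination of the ring oxygen, may cause E2 loss of HBr or HCl, or may give incomplete Z selectivity. The fallback sets out from 27 and comes back at 32; it builds the enyne by Wittig olefination and cross-coupling. Stork–Zhao olefination of 27 (Ph3P+CH2I I−, NaN(SiMe3)2, HMPA, THF, −78 °C) should give the (Z)-vinyl iodide F7. Sonogashira coupling with trimethylsilylacetylene (Pd(PPh3)4, CuI, Et2NH, rt) takes place at the C–I bond and leaves the trisubstituted bromoalkene, giving the silyl enyne F8. Mild desilylation (K2CO3, MeOH, 0 °C) gives 32.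

Further compounds
F1 | step 12 | (3R,4R,6E)-4-(allyloxy)-7-bromonona-1,6-dien-3-ol | C=C[C@@H](O)[C@H](OCC=C)C/C=C(/Br)CC
F2 | step 12 | tert-butyldimethylsilyl ether of F1 | C=C[C@@H](O[Si](C)(C)C(C)(C)C)[C@H](OCC=C)C/C=C(/Br)CC
F3 | step 12 | (2R,3R)-2-[(E)-3-bromopent-2-enyl]-3-[(tert-butyldimethylsilyl)oxy]-3,6-dihydro-2H-pyran | C1O[C@H](C/C=C(/Br)CC)[C@H](O[Si](C)(C)C(C)(C)C)C=C1
F4 | step 12 | (2R,3R)-2-[(E)-3-bromopent-2-enyl]-3-[(tert-butyldimethylsilyl)oxy]-3,4-dihydro-2H-pyran | C1=CO[C@H](C/C=C(/Br)CC)[C@H](O[Si](C)(C)C(C)(C)C)C1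
F5 | step 12 | epoxide of F4 with the epoxide oxygen anti to the silyloxy group | O1[C@H]2O[C@H](C/C=C(/Br)CC)[C@H](O[Si](C)(C)C(C)(C)C)C[C@H]21
F6 | step 16 | chloromethanesulfonate of 24 | C=CC[C@H]1O[C@H](C/C=C(/Br)CC)[C@H](OS(=O)(=O)CCl)C[C@@H]1Cl
F7 | step 18 | (2R,3S,5S,6R)-5-bromo-6-[(E)-3-bromopent-2-enyl]-3-chloro-2-[(Z)-3-iodoprop-2-enyl]oxane | I/C=C\C[C@H]1O[C@H](C/C=C(/Br)CC)[C@@H](Br)C[C@@H]1Cl
F8 | step 18 | (2R,3S,5S,6R)-5-bromo-6-[(E)-3-bromopent-2-enyl]-3-chloro-2-[(Z)-5-(trimethylsilyl)pent-2-en-4-ynyl]oxane | C[Si](C)(C)C#C/C=C\C[C@H]1O[C@H](C/C=C(/Br)CC)[C@@H](Br)C[C@@H]1Cl
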